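**Retrosynthetic overview**

1. Feature: the acyclic core ArCH2–CH(CH3)–CH(CH3)–CH2Ar. Its two adjacent (R,R) methine carbons, each bearing one CH3, are the CH3–CH–CH–CH3 unit of trans-but-2-ene with two arylmethyl groups added to the same face. Both stereocentres can therefore be set once, on a C4 bis(boronate), before either aryl ring is attached.
2. Sauriol A 13 ⇒ bis-acetonide 12 (hydrolysis of two catechol acetonides) ⇒ bis(benzylic boronate) 11 (both benzylic C–B bonds to C–H).
3. 11 ⇒ (2S,3S)-2,3-bis(pinacolboryl)butane 8 plus two lithiated benzylic carbamates from 4: both CH(CH3)–CH(Ar) bonds by a twofold 1,2-metallate rearrangement with retention.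
4. 8 ⇐ (E)-but-2-ene 5 + bis(catecholato)diboron 6 (Rh/Quinap syn-diboration, pinacol exchange); 4 ⇐ 3,4-dihydroxy-5-methoxybenzaldehyde 1 (acetonide, reduction, carbamoylation).
5. No ring of the target is formed: both benzene rings come from 1. The only rings made are auxiliary (the dioxole in step 1, the dioxaborolanes in step 4) and all are gone after step 7.

Key step: step 5

Assumption: (R)-Quinap is taken to deliver the (S,S) product from trans-1,2-dialkylethenes; the sense is to be checked by oxidising an aliquot of 8 to butane-2,3-diol, and (S)-Quinap is used if it proves opposite.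

**Route**

Step 1
Reactants: 1 3,4-dihydroxy-5-methoxybenzaldehyde
Product: 2 7-methoxy-2,2-dimethyl-1,3-benzodioxole-5-carbaldehyde
Conditions: 2,2-dimethoxypropane, p-TsOH (cat.), toluene, reflux, MeOH removed over 4 Å MS; brief 1 M aq. HCl wash
Reagents that add atoms: 2,2-dimethoxypropane, COC(C)(C)OC
Why: Acid-catalysed transketalisation closes the five-membered aryl ketal as methanol is removed, and the acid wash returns any aldehyde dimethyl acetal to the aldehyde without opening the catechol acetonide.

Step 2
Reactants: 2 7-methoxy-2,2-dimethyl-1,3-benzodioxole-5-carbaldehyde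
Product: 3 (7-methoxy-2,2-dimethyl-1,3-benzodioxol-5-yl)methanol
Conditions: NaBH4, MeOH, 0 °C
Reagents that add atoms: none
Why: Borohydride reduction of an aryl aldehyde; the aryl ketal and the methyl ether are inert to hydride.

Step 3
Reactants: 3 (7-methoxy-2,2-dimethyl-1,3-benzodioxol-5-yl)methanol
Product: 4 (7-methoxy-2,2-dimethyl-1,3-benzodioxol-5-yl)methyl N,N-diisopropylcarbamate
Conditions: NaH, THF, 0 °C; then iPr2NCOCl, rt → 60 °C
Reagents that add atoms: N,N-diisopropylcarbamoyl chloride, CC(C)N(C(C)C)C(Cl)=O
Why: O-Carbamoylation of the sodium benzylic alkoxide installs the hindered carbamate that later directs benzylic lithiation and acts as the leaving group.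

Step 4
Reactants: 5 (E)-but-2-ene (excess, condensed); 6 bis(catecholato)diboron
Product: 8 (2S,3S)-2,3-bis(4,4,5,5-tetramethyl-1,3,2-dioxaborolan-2-yl)butane, via bis(catecholboronate) 7 (not isolated)
Conditions: (nbd)Rh(acac) (5 mol %), (R)-Quinap (5 mol %), THF, rt, sealed vessel; then pinacol, rt
Reagents that add atoms: pinacol, CC(C)(O)C(C)(C)O
Why: Rh(I)-catalysed enantioselective alkene diboration (B–B oxidative addition, insertion, reductive elimination) adds both boryl groups to one face, so the (E)-geometry fixes the C2-symmetric relative configuration and the Quinap ligand selects the face that gives (2S,3S); pinacol then displaces catechol to give the stable pinacol ester.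

Step 5
Reactants: 4 (7-methoxy-2,2-dimethyl-1,3-benzodioxol-5-yl)methyl N,N-diisopropylcarbamate (2.4 equiv); 8 (2S,3S)-2,3-bis(4,4,5,5-tetramethyl-1,3,2-dioxaborolan-2-yl)butane (1.0 equiv)
Product: 11 (2R,3R)-1,4-bis(7-methoxy-2,2-dimethyl-1,3-benzodioxol-5-yl)-2,3-dimethyl-1,4-bis(4,4,5,5-tetramethyl-1,3,2-dioxaborolan-2-yl)butane (mixture of C1/C4 epimers), via lithiated carbamate 9 (not isolated), via dilithium bis(boronate complex) 10 (not isolated)
Conditions: 4, s-BuLi (2.3 equiv), TMEDA, Et2O, −78 °C; then 8, −78 °C, 2 h; then MgBr2 in MeOH, −78 °C → rt; aqueous work-up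
Reagents that add atoms: none
Why: s-BuLi/TMEDA removes a benzylic proton of 4 to give the dipole-stabilised carbenoid 9, which adds to each trigonal boron of 8 at −78 °C to give the bis(boronate complex) 10; on warming with MgBr2 each complex undergoes a 1,2-metallate shift in which the CH(CH3) carbon moves from boron to the benzylic carbon as the carbamate leaves, forming the two CH(CH3)–CH(Ar) bonds. The closest known reaction type is the lithiation–borylation homologation of secondary alkyl pinacol boronic esters with lithiated benzylic carbamates, together with the twofold carbenoid homologation of alkene-diboration products. No ring is closed. The two benzylic boron-bearing centres arise without control from the configurationally labile racemic carbenoid and are left as an epimer mixture because step 6 turns them into CH2, whereas the two CH(CH3) centres are not new and keep their configuration because a migrating group is transferred with retention (the change of descriptor from S in 8 to R in 11 is a priority effect only). The selectivity needed is one homologation at each boron and no more: both borons are complexed at −78 °C before any migration begins, s-BuLi is kept in deficit to 4 so that no sec-butyl ate complex forms, and the methanol destroys surplus 9 before warming so that the new, more hindered benzylic boronates cannot be homologated again.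

Step 6
Reactants: 11 (2R,3R)-1,4-bis(7-methoxy-2,2-dimethyl-1,3-benzodioxol-5-yl)-2,3-dimethyl-1,4-bis(4,4,5,5-tetramethyl-1,3,2-dioxaborolan-2-yl)butane
Product: 12 (2R,3R)-1,4-bis(7-methoxy-2,2-dimethyl-1,3-benzodioxol-5-yl)-2,3-dimethylbutane
Conditions: TBAF·3H2O, toluene, 80 °C, Ar
Reagents that add atoms: none
Why: Fluoride-promoted protodeboronation of benzylic boronic esters: the fluoroborate ate complex gives up its benzylic carbon to a proton of the hydrate water, so both epimeric CH(Bpin) centres become CH2 while the neighbouring methine stereocentres are not involved.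

Step 7
Reactants: 12 (2R,3R)-1,4-bis(7-methoxy-2,2-dimethyl-1,3-benzodioxol-5-yl)-2,3-dimethylbutane
Product: 13 Sauriol A, 5,5'-[(2R,3R)-2,3-dimethylbutane-1,4-diyl]bis(3-methoxybenzene-1,2-diol)
Conditions: TFA–H2O (9:1), rt, degassed, Ar
Reagents that add atoms: none
Why: Acid-catalysed ketal hydrolysis frees both catechols; the aryl methyl ethers and the saturated chain are inert to aqueous acid, and air is excluded because the catechols oxidise readily.

**Compound list**

1 | 3,4-dihydroxy-5-methoxybenzaldehyde | COc1cc(C=O)cc(O)c1O | starting material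
2 | 7-methoxy-2,2-dimethyl-1,3-benzodioxole-5-carbaldehyde | COc1cc(C=O)cc2c1OC(C)(C)O2 | intermediate
3 | (7-methoxy-2,2-dimethyl-1,3-benzodioxol-5-yl)methanol | COc1cc(CO)cc2c1OC(C)(C)O2 | intermediate
4 | (7-methoxy-2,2-dimethyl-1,3-benzodioxol-5-yl)methyl N,N-diisopropylcarbamate | COc1cc(COC(=O)N(C(C)C)C(C)C)cc2c1OC(C)(C)O2 | intermediate
5 | (E)-but-2-ene | C/C=C/C | starting material
6 | bis(catecholato)diboron | B1(Oc2ccccc2O1)B1Oc2ccccc2O1 | starting material
7 | (2S,3S)-2,3-bis(1,3,2-benzodioxaborol-2-yl)butane | B1(Oc2ccccc2O1)[C@@H](C)[C@H](C)B1Oc2ccccc2O1 | intermediate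
8 | (2S,3S)-2,3-bis(4,4,5,5-tetramethyl-1,3,2-dioxaborolan-2-yl)butane | CC1(C)OB(OC1(C)C)[C@@H](C)[C@H](C)B1OC(C)(C)C(C)(C)O1 | intermediate
9 | lithio(7-methoxy-2,2-dimethyl-1,3-benzodioxol-5-yl)methyl N,N-diisopropylcarbamate (racemic, TMEDA-solvated) | [Li]C(OC(=O)N(C(C)C)C(C)C)c1cc(OC)c2OC(C)(C)Oc2c1 | intermediate
10 | dilithium bis(boronate complex) of 8 with two units of 9 (benzylic epimers) | [Li+].[Li+].COc1cc(C(OC(=O)N(C(C)C)C(C)C)[B-]2(OC(C)(C)C(C)(C)O2)[C@@H](C)[C@H](C)[B-]2(OC(C)(C)C(C)(C)O2)C(OC(=O)N(C(C)C)C(C)C)c2cc(OC)c3OC(C)(C)Oc3c2)cc2c1OC(C)(C)O2 | intermediate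
11 | (2R,3R)-1,4-bis(7-methoxy-2,2-dimethyl-1,3-benzodioxol-5-yl)-2,3-dimethyl-1,4-bis(4,4,5,5-tetramethyl-1,3,2-dioxaborolan-2-yl)butane (C1/C4 epimers) | COc1cc(C(B3OC(C)(C)C(C)(C)O3)[C@@H](C)[C@H](C)C(B3OC(C)(C)C(C)(C)O3)c3cc(OC)c4OC(C)(C)Oc4c3)cc2c1OC(C)(C)O2 | intermediate
12 | (2R,3R)-1,4-bis(7-methoxy-2,2-dimethyl-1,3-benzodioxol-5-yl)-2,3-dimethylbutane | COc1cc(C[C@@H](C)[C@H](C)Cc3cc(OC)c4OC(C)(C)Oc4c3)cc2c1OC(C)(C)O2 | intermediate
13 | Sauriol A | COc1cc(C[C@@H](C)[C@H](C)Cc2cc(O)c(O)c(OC)c2)cc(O)c1O | target

**Step count**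

Total steps: 7. Longest linear sequence: 6 (steps 1, 2, 3, 5, 6, 7).

**Steps most likely to fail**

Step 5. The second boron may not take up the carbenoid next to the first ate centre (steric and electrostatic hindrance), complexation may reverse on warming, or the new benzylic boronates may be homologated further. The fallback sets out from 8 and 2 and returns at 12; it introduces the CH2 and the aryl group separately. Bis(boronate) 8 would be homologated at both borons with chloromethyllithium (BrCH2Cl, n-BuLi, THF, −78 °C → rt; Matteson-type insertion with retention) to give (2R,3R)-2,3-dimethyl-1,4-bis(pinacolboryl)butane F1. Aldehyde 2 would be oxidised (mCPBA, CH2Cl2; Baeyer–Villiger) to the aryl formate F2, saponified (KOH, MeOH–H2O) to the phenol F3, and converted (Tf2O, pyridine, CH2Cl2) into the aryl triflate F4. A twofold B-alkyl Suzuki–Miyaura coupling of F1 with F4 (Pd(OAc)2, RuPhos, K3PO4, toluene–H2O, 90 °C) should then give 12 directly, bypassing 11 and step 6.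

Step 6. Protonolysis of the C–B bond may be sluggish at secondary benzylic centres bearing electron-rich aryl groups and stall after one boron is removed. The fallback sets out from 11 and returns at 12. Oxidation with retention (H2O2, NaOH, THF–H2O, 0 °C) would give the 1,4-diol F5 as benzylic epimers. Hydrogenolysis of both benzylic C–O bonds (H2, Pd(OH)2/C, EtOAc–AcOH, rt) should then give 12. No benzylic ketone is passed through, so the adjacent methine centres cannot enolise, and strong acid is avoided so that no benzylic cation attacks the other arene.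

Step 4. The diboration may give insufficient enantioselectivity, or alkene isomerisation and β-hydride elimination may compete while the volatile alkene is lost. The fallback sets out from 5 and returns at 12; it replaces asymmetric catalysis by resolution. Pt(dba)2-catalysed syn-diboration of 5 with bis(pinacolato)diboron (toluene, 50 °C) would give 8 as the racemate, that is, together with its (2R,3R)-enantiomer F6. The racemate would be taken through steps 5 and 6 as written, giving 11 and 12 together with the mirror-image bis(benzylic boronate) F7 and the mirror-image bis-acetonide F8. Preparative HPLC on a chiral stationary phase would then return enantiopure 12 before step 7.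

**Further compounds**

F1 | step 5 | (2R,3R)-2,3-dimethyl-1,4-bis(4,4,5,5-tetramethyl-1,3,2-dioxaborolan-2-yl)butane | CC1(C)OB(OC1(C)C)C[C@@H](C)[C@H](C)CB1OC(C)(C)C(C)(C)O1
F2 | step 5 | (7-methoxy-2,2-dimethyl-1,3-benzodioxol-5-yl) formate | COc1cc(OC=O)cc2c1OC(C)(C)O2
F3 | step 5 | 7-methoxy-2,2-dimethyl-1,3-benzodioxol-5-ol | COc1cc(O)cc2c1OC(C)(C)O2
F4 | step 5 | (7-methoxy-2,2-dimethyl-1,3-benzodioxol-5-yl) trifluoromethanesulfonate | COc1cc(OS(=O)(=O)C(F)(F)F)cc2c1OC(C)(C)O2
F5 | step 6 | 1,4-bis(7-methoxy-2,2-dimethyl-1,3-benzodioxol-5-yl)-2,3-dimethylbutane-1,4-diol (benzylic epimers, C2/C3 as in 12) | COc1cc(C(O)[C@@H](C)[C@H](C)C(O)c3cc(OC)c4OC(C)(C)Oc4c3)cc2c1OC(C)(C)O2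
F6 | step 4 | (2R,3R)-2,3-bis(4,4,5,5-tetramethyl-1,3,2-dioxaborolan-2-yl)butane (enantiomer of 8) | CC1(C)OB(OC1(C)C)[C@H](C)[C@@H](C)B1OC(C)(C)C(C)(C)O1
F7 | step 4 | (2S,3S)-1,4-bis(7-methoxy-2,2-dimethyl-1,3-benzodioxol-5-yl)-2,3-dimethyl-1,4-bis(4,4,5,5-tetramethyl-1,3,2-dioxaborolan-2-yl)butane (enantiomeric series of 11, C1/C4 epimers) | COc1cc(C(B3OC(C)(C)C(C)(C)O3)[C@H](C)[C@@H](C)C(B3OC(C)(C)C(C)(C)O3)c3cc(OC)c4OC(C)(C)Oc4c3)cc2c1OC(C)(C)O2
F8 | step 4 | (2S,3S)-1,4-bis(7-methoxy-2,2-dimethyl-1,3-benzodioxol-5-yl)-2,3-dimethylbutane (enantiomer of 12) | COc1cc(C[C@H](C)[C@@H](C)Cc3cc(OC)c4OC(C)(C)Oc4c3)cc2c1OC(C)(C)O2
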